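## Analysis of the target

The target 40 is a diacetylated C30 bis(perhydrobenzoxepine): two trans-fused bicycles, each a cyclohexane (rings A and D) fused to an oxepane (rings B and C), joined through their cyclohexane carbons by a CH2–CH2 tether. The two halves have the same absolute sense at corresponding centres: in each, the ring-fusion CH–O hydrogen is anti to the angular methyl, the tether-bearing CH is cis to that methyl, and the oxepane carbinol oxygen is cis to the ring-fusion hydrogen. The ninth stereocentre is the tertiary acetate carbon of ring D, whose acetoxy group is axial, syn to the angular methyl and cis to the tether. The halves differ at two sites only: ring A has an exocyclic methylene where ring D has the C(Me)OAc carbon, and the ring B carbinol is free where the ring C carbinol is acetylated. The sensitive groups are the tertiary acetate (hard to make, prone to elimination), the 1,1-disubstituted alkene (hydrogenation, acid isomerisation) and two nearly identical secondary carbinols, of which only one may end up acylated. The difficulty lies in the contiguous stereocentres around each quaternary carbon (four in ring D, three in ring A) and in seven-membered ethers whose C(Me)2–O carbon sits next to a carbinol. The strategy rests on exactly this last feature: in ring C, and again in ring B, the carbinol carbon is bonded to the fully substituted ether carbon, and that bond can be formed by adding an aldehyde-derived ketyl to the β-carbon of a β-alkoxycrotonate on the ring-fusion oxygen, with one of the two methyls arriving as a CH2CO2R arm.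

## Retrosynthetic reasoning

**End game (40 back to 36).** The free ring B carbinol is carried as its triethylsilyl ether 39. In each C(Me)2–O group one methyl is traced back to a CH2CO2H arm (bis-redox-active ester 38, diacid 37, diallyl ester 36). This turns both gem-dimethyl ether carbons into former crotonate β-carbons. Both arms are excised together at the very end, so one deprotection, one activation and one decarboxylation serve both halves. Allyl esters are used because ring A already carries its methylene by then, which rules out hydrogenolysis. The silyl ether is needed because activating the acetic acid arm next to a free hydroxyl would lactonise.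

**Ring B (35 back to 30).** The bond between the ring B carbinol carbon and the ether carbon is cut, giving aldehyde 34 with an (E)-alkoxycrotonate on the ring-fusion oxygen. This is the same reaction that makes ring C, run a second time. Ring B is closed after the ring C carbinol has been acetylated (23), so the one carbinol that must stay free is simply the one formed last. The aldehyde comes from a PMB ether (33, 32) and the crotonate from alcohol 31 and ynoate 18.

**Methylene and tether (30 back to 25 and 6).** The methylene of 30 comes from ketone 29. It is installed before ring B is closed, because a ketone 1,6 to the aldehyde would divert the ketyl into pinacol closure. The tether is cut at the bond between the ring A CH and its CH2 (29 from enone 28, aldol 26, enol silane 6 and aldehyde 25). That carbon is the enol carbon that conjugate addition with silyl trapping delivers regiospecifically; no other method makes the hindered position beside the quaternary carbon nucleophilic. The union is run as a Lewis-acid-mediated addition of 6 itself, so the ester-rich aldehyde 25 never meets a basic enolate. A cut in the middle of the tether would need substitution at doubly β-branched centres, or an olefination followed by a hydrogenation that the later alkene forbids. The stereocentre is set when the enolate from conjugate reduction is protonated.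

**Arm of the diacetate half (25 back to 22).** Aldehyde 25 comes from the TBDPS ether 23 by desilylation (24) and oxidation. Acetate 23 comes from the key-step product 22.

**Key disconnection (22 back to 21).** In ring C the bond between the carbinol carbon and the ether carbon is cut. The forward step must close a seven-membered ether onto a fully substituted carbon and put the hydroxyl cis to the ring-fusion hydrogen. A samarium chelate between ketyl and ester oxygen provides that control.

**Key-step precursor (21 back to 14).** The aldehyde of 21 is revealed last, by oxidation of alcohol 20 after oxidative removal of a PMB group from 19. An alkene precursor would need ozone or osmium in the presence of the enol ether, and an acetal would need aqueous acid. Crotonate 19 comes from alcohol 15 and ynoate 18 (from acid 16 and bromide 17). Alcohol 15 comes from 14 by removing a triethylsilyl ether beside a TBDPS ether, a PMB ether and the tertiary acetate. This order of three unmaskings dictates the three protecting groups.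

**Ring D substituents (14 back to 8).** The tertiary acetate of 14 is cut to ketone 12 and a methyl nucleophile; the alkoxide is acetylated in the same flask. The two-carbon arm of 12 is introduced by aldol addition of enolate 8 to aldehyde 7, dehydration (11) and conjugate reduction. It is not introduced by alkylating the enolate. An electrophile would enter anti to the axial methyl and end up trans to it. A proton entering on that face leaves the arm cis to the methyl, as required.

**Common intermediate (8 and 6 back to 1).** Enol silane 6 stores the regiochemistry for both halves. It is made by conjugate addition of the organometallic from bromide 5 to enone 4 anti to the silyloxy group. For ring D, MeLi releases lithium enolate 8 from it (step 5). For ring A, 6 adds directly to aldehyde 25 under Lewis acid activation (step 18). Because the two halves are pseudo-C2-related, the same enantiomer of 6 serves both. Enone 4 comes from 2-methylcyclohex-2-en-1-one 1 by enantioselective reduction (2), silylation (3) and allylic oxidation. The carbinol centre of 2 is the source of all absolute configuration.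

## Alternatives that were turned down

**Alternative 1:** Rings A and B of the methylene half would be cut back to a 2,2-dimethyl-3(2H)-furanone whose C5 chain ends in an isopropenyl group. Irradiation would give the intramolecular [2+2] adduct A1. In A1 the oxygen-bearing furanone carbon is bonded to the methyl-bearing alkene carbon and the α-carbon to the former CH2, so ring A and a cyclobutane form together. Cleavage of the cyclobutane bond between the two former enone carbons would then enlarge the furanone to the oxepane.
- For it: the C(Me)2–O carbon and the adjacent oxygenated carbon come intact from a simple heterocycle, so no arm has to be excised. On that point it is better than the chosen route. Ring A and the quaternary carbon also arise in one step.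
- Against it: three stereochemical events lack a strong control element. These are the facial course of the cycloaddition (steered only by the arm-bearing CH on a flexible tether), the delivery of hydrogen to the ring-fusion carbon after fragmentation, and the reduction of the furanone ketone to the carbinol. The fragmentation also competes with simple cycloreversion. A1 is only a ketal-protected methylene half; the diacetate half, the tertiary acetate and the union remain open.
- Comparison: the chosen route is longer at this point, but it sets the ring-fusion centre before ring closure and the carbinol through a chelate.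

**Alternative 2:** Ring A would be cut across two bonds: the one between the angular-methyl carbon and the tether-bearing CH, and the one between a ring CH2 and the carbon that later carries the methylene. The components are a 7-vinyl tetrahydrooxepine (ring B complete) and an (E)-enal built on the finished diacetate half. A chiral Lewis acid would promote the Diels–Alder reaction to A2.
- For it: this is the most convergent plan. It unites the halves and forms ring A, the quaternary carbon and the tether stereocentre at once. In convergence it is clearly stronger than the chosen route, which builds ring A linearly on the diacetate half. The regiochemistry is also matched (2-alkoxy diene, oxygen para to formyl).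
- Against it: the diene terminus that becomes the quaternary carbon is fully substituted, and the dienophile is a β-alkyl enal. This slow pairing needs strong activation, which the acid-labile dienyl ether may not survive. Facial selectivity would have to come from a remote silyloxy centre and the catalyst acting on two chiral partners. Afterwards the enol ether must be reduced to the trans ring fusion and the formyl group converted into the methylene. Both partners still need a ring synthesis of their own, the enal in particular a ring C synthesis.
- Comparison: the chosen route gives up convergence for bond formations with known facial preferences (anti addition, axial-methyl shielding, chelation).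

**Alternative 3:** Rings C and D would be cut together, at the O–C(Me)2 bond and at the bond between the methyl-bearing quaternary carbon and the α-carbon of the ring D ketone. The precursor is an acyclic bis-epoxide ending in an enol silane. Me3SiOTf would activate the terminal epoxide, the internal epoxide oxygen would attack its tertiary carbon, and the enol silane would open the resulting epoxonium ion to give A3.
- For it: two rings, the quaternary carbon, the carbinol, the gem-dimethyl group and the ring D ketone arise in one step, from stereocentres set by asymmetric epoxidation. In step count this is clearly stronger than the chosen route, and there is no arm to excise.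
- Against it: three selectivities must coincide. The terminal epoxide must open endo at its tertiary carbon rather than by exo attack. The enol silane must open the epoxonium ion anti at the more substituted carbon, creating a quaternary centre. The enol silane geometry, hard to fix for an unsymmetrical ketone, decides the arm-bearing centre. Cationic cascades of this kind are also diverted by elimination, 1,2-shifts and premature capture.
- Comparison: the chosen route is longer, but each centre is set in a separate step and a failure at one step does not scramble the others.

Key step: step 14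

Assumption: the reduction of enone 1 is taken to follow the usual model with the alkenyl branch as the large group, so the (S)-oxazaborolidine gives (R)-2; were the sense opposite, the (R)-catalyst would be used and nothing else changes.

## Route

Step 1
Reactants: 1 2-methylcyclohex-2-en-1-one
Product: 2 (R)-2-methylcyclohex-2-en-1-ol
Conditions: (S)-2-methyl-CBS-oxazaborolidine (10 mol %), catecholborane, toluene, −78 °C; aq. NaOH
Reagents that add atoms: none
Why: Corey–Bakshi–Shibata reduction; with the trisubstituted alkenyl carbon as the large group the (S)-catalyst should deliver hydride to the face that gives the (R)-carbinol, the centre from which all other stereocentres of both halves are derived.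

Step 2
Reactants: 2 (R)-2-methylcyclohex-2-en-1-ol
Product: 3 (R)-triethyl[(2-methylcyclohex-2-en-1-yl)oxy]silane
Conditions: TESCl, imidazole, CH2Cl2, 0 °C to rt
Reagents that add atoms: chlorotriethylsilane, CC[Si](Cl)(CC)CC
Why: Standard silylation of a secondary allylic alcohol; the triethylsilyl group is chosen because mild acid removes it later beside a TBDPS ether, a PMB ether and acetates.

Step 3
Reactants: 3 (R)-triethyl[(2-methylcyclohex-2-en-1-yl)oxy]silane
Product: 4 (R)-3-methyl-4-(triethylsilyloxy)cyclohex-2-en-1-one
Conditions: Rh2(cap)4 (dirhodium tetracaprolactamate, 1 mol %), t-BuOOH (70 % in water), K2CO3, CH2Cl2, rt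
Reagents that add atoms: tert-butyl hydroperoxide, CC(C)(C)OO
Why: Catalytic allylic C–H oxidation with tert-butyl hydroperoxide; the only allylic ring CH2 should be oxidised to the ketone, the carbinol C–H being shielded by the silyl group and the methyl C–H being primary, so the γ-silyloxy enone forms without touching the stereocentre.

Step 4
Reactants: 4 (R)-3-methyl-4-(triethylsilyloxy)cyclohex-2-en-1-one; 5 1-[(3-bromopropoxy)methyl]-4-methoxybenzene (as its Grignard reagent, made in the flask)
Product: 6 trimethylsilyl enol ether of the (3R,4R)-3-[3-(4-methoxybenzyloxy)propyl]-3-methyl-4-(triethylsilyloxy)cyclohexanone (enol double bond toward the quaternary carbon; propyl chain trans to the silyloxy group)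
Conditions: 5, Mg, THF; then CuBr·SMe2 (10 mol %), TMSCl, HMPA, 4, THF, −78 °C; Et3N, cold aq. NaHCO3
Reagents that add atoms: chlorotrimethylsilane, C[Si](C)(C)Cl
Why: Copper-catalysed conjugate addition of a Grignard reagent accelerated by TMSCl; allylic strain with the 3-methyl group holds the silyloxy group pseudo-axial, so the alkyl group should add anti to it and create the quaternary carbon with the chain trans to oxygen, while silylation stores the enolate regiospecifically.

Step 5
Reactants: 6 trimethylsilyl enol ether; 7 2-(tert-butyldiphenylsilyloxy)acetaldehyde
Product: 9 β-hydroxy ketone (aldol adduct; both new centres as a mixture), via lithium enolate 8 (not isolated)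
Conditions: MeLi, THF, 0 °C; then 7, −78 °C; AcOH, −78 °C
Reagents that add atoms: none
Why: MeLi cleaves the enol silane to the regiodefined lithium enolate, which undergoes aldol addition to the reactive α-silyloxy aldehyde at low temperature; the configuration of the two new centres does not matter because one is removed in step 6 and the other reset in step 7.

Step 6
Reactants: 9 β-hydroxy ketone
Product: 11 2-[2-(tert-butyldiphenylsilyloxy)ethylidene] ketone (E/Z mixture), via mesylate 10 (not isolated)
Conditions: MsCl, Et3N, DMAP (cat.), CH2Cl2, 0 °C to rt
Reagents that add atoms: none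
Why: Mesylation and E1cB elimination of a β-mesyloxy ketone; the quaternary carbon on the other side allows only the exocyclic enone, and triethylamine is too weak to deconjugate it toward the silyloxy group.

Step 7
Reactants: 11 2-alkylidene ketone
Product: 12 (2R,3R,4R)-2-[2-(tert-butyldiphenylsilyloxy)ethyl]-3-[3-(4-methoxybenzyloxy)propyl]-3-methyl-4-(triethylsilyloxy)cyclohexan-1-one
Conditions: [(Ph3P)CuH]6, H2O (5 equiv), toluene, rt
Reagents that add atoms: none
Why: Conjugate reduction by a phosphine-stabilised copper hydride, which leaves silyl ethers and the PMB ether alone; the copper enolate should be protonated axially on the face opposite the axial ring methyl (chain and silyloxy group stay equatorial), which puts the arm equatorial and cis to the methyl, the arrangement also expected to be favoured at equilibrium.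

Step 8
Reactants: 12 ring D ketone
Product: 14 (1S,2R,3R,4R)-2-[2-(tert-butyldiphenylsilyloxy)ethyl]-3-[3-(4-methoxybenzyloxy)propyl]-1,3-dimethyl-4-(triethylsilyloxy)cyclohexyl acetate, via dichlorocerium alkoxide 13 (not isolated)
Conditions: MeLi, CeCl3, THF, −78 °C; then Ac2O, −78 °C to rt
Reagents that add atoms: methyllithium, [Li]C; acetic anhydride, CC(=O)OC(C)=O
Why: Organocerium addition to an enolisable hindered ketone; the axial methyl on the β-carbon blocks axial attack, so the methyl group should enter equatorially and leave the oxygen axial, syn to the ring methyl and cis to the arm, and acylation of the alkoxide in the same flask avoids a separate esterification of a crowded tertiary alcohol.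

Step 9
Reactants: 14 tertiary acetate
Product: 15 (1S,2R,3R,4R)-2-[2-(tert-butyldiphenylsilyloxy)ethyl]-4-hydroxy-3-[3-(4-methoxybenzyloxy)propyl]-1,3-dimethylcyclohexyl acetate
Conditions: PPTS, MeOH, rt
Reagents that add atoms: none
Why: Acid-catalysed methanolysis of a triethylsilyl ether is far faster than that of a primary TBDPS ether; the PMB ether and the tertiary acetate are inert to PPTS.

Step 10
Reactants: 16 but-2-ynoic acid; 17 allyl bromide
Product: 18 allyl but-2-ynoate
Conditions: K2CO3, DMF, rt
Reagents that add atoms: none
Why: O-Alkylation of a carboxylate by SN2 displacement on an allylic bromide; the mild carbonate base avoids isomerisation of the alkyne.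

Step 11
Reactants: 15 ring D alcohol; 18 allyl but-2-ynoate
Product: 19 (E)-β-alkoxycrotonate of 15 (allyl (E)-3-alkoxybut-2-enoate on the ring oxygen)
Conditions: PMe3 (0.3 equiv), 18 (3 equiv), CH2Cl2, rt
Reagents that add atoms: none
Why: Phosphine-catalysed oxa-Michael addition of an alcohol to an ynoate: PMe3 adds to 18 to give a basic zwitterion that deprotonates the alcohol, the alkoxide adds to the β-carbon, and protonation should give the (E)-alkoxycrotonate; the small, strongly nucleophilic phosphine is chosen because the alcohol is neopentyl-like.

Step 12
Reactants: 19 alkoxycrotonate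
Product: 20 primary alcohol (3-hydroxypropyl chain on the quaternary carbon)
Conditions: DDQ, CH2Cl2/pH 7 buffer, 0 °C to rt
Reagents that add atoms: none
Why: Oxidative cleavage of the p-methoxybenzyl ether by DDQ (hydride abstraction, hydrolysis of the oxocarbenium ion); the push–pull enol ether, the allyl ester and the silyl ether are not electron-rich enough to react.

Step 13
Reactants: 20 primary alcohol
Product: 21 aldehyde (E)-β-alkoxycrotonate (3-oxopropyl chain on the quaternary carbon; key-step precursor)
Conditions: Dess–Martin periodinane, NaHCO3, CH2Cl2, 0 °C to rt
Reagents that add atoms: none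
Why: Dess–Martin oxidation under buffered, non-aqueous conditions gives the aldehyde without exposing the enol ether to acid or ozone.

Step 14
Reactants: 21 aldehyde (E)-β-alkoxycrotonate
Product: 22 ring C hydroxy oxepane with allyl ester arm (trans-fused; hydroxyl cis to the ring-fusion hydrogen and trans to the CH2CO2allyl arm)
Conditions: SmI2 (3 equiv), MeOH (3 equiv), THF, 0 °C to rt
Reagents that add atoms: none
Why: SmI2 transfers an electron to the aldehyde of 21; the ketyl, bound to trivalent samarium, adds to the β-carbon of the (E)-alkoxycrotonate, a second electron reduces the α-ester radical to a samarium enolate, and methanol protonates it. The closest known reaction type is the SmI2-induced reductive cyclisation of aldehydes onto β-alkoxyacrylates and β-alkoxycrotonates, used for trans-fused tetrahydropyrans and oxepanes with angular methyl groups. Ring C closes in a 7-exo-trig mode, the new bond joining the carbinol carbon to the ether carbon. The carbinol centre is controlled by the chelate in which samarium bridges the ketyl oxygen and the ester carbonyl oxygen, which forces the ketyl C–O bond and the ester arm to opposite sides of the forming ring. The ether carbon is controlled by the s-trans crotonate lying in a chair-like array with its β-methyl syn to the ring-fusion hydrogen across the oxygen; the two relations together put the hydroxyl cis to the ring-fusion hydrogen, and the ether-carbon centre is erased later. The step needs chemoselective reduction of the aldehyde beside an allyl ester, an acetate and a silyl ether, which SmI2 without polar additives should provide, and it needs addition to outrun simple reduction and pinacol coupling. The substrate secures this through the quaternary carbon that carries the aldehyde chain and the equatorial C–O bond on the neighbouring ring carbon, which hold ketyl and acceptor within reach, and through the absence of any other ketone or aldehyde.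

Step 15
Reactants: 22 ring C hydroxy oxepane
Product: 23 ring C acetate (diacetate with allyl ester arm and TBDPS-protected arm)
Conditions: Ac2O, pyridine, DMAP, CH2Cl2, rt
Reagents that add atoms: acetic anhydride, CC(=O)OC(C)=O
Why: DMAP-catalysed acetylation of the hindered secondary alcohol; this fixes the ring C acetate before the second carbinol exists, so no selective acylation is ever needed.

Step 16
Reactants: 23 diacetate silyl ether
Product: 24 primary alcohol (2-hydroxyethyl arm on ring D)
Conditions: TBAF, AcOH, THF, rt
Reagents that add atoms: none
Why: Fluoride cleavage of the primary TBDPS ether, buffered with acetic acid so that the β-alkoxy ester is not exposed to basic fluoride and the acetates do not migrate.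

Step 17
Reactants: 24 primary alcohol
Product: 25 diacetate-half aldehyde (2-oxoethyl arm on ring D)
Conditions: Dess–Martin periodinane, NaHCO3, CH2Cl2, 0 °C to rt
Reagents that add atoms: none
Why: Dess–Martin oxidation to a β-branched aldehyde; no leaving group is β to the formyl group, so the aldehyde is stable toward elimination.

Step 18
Reactants: 6 trimethylsilyl enol ether (second portion); 25 diacetate-half aldehyde
Product: 26 β-hydroxy ketone joining both halves (mixture at the two new centres)
Conditions: 6 (1.5 equiv), 25, BF3·OEt2 (1.2 equiv), CH2Cl2, −78 °C; aq. NaHCO3
Reagents that add atoms: none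
Why: Mukaiyama aldol addition; BF3 activates only the aldehyde of the finished diacetate half, and the enol silane that also supplied ring D attacks it through the one carbon that conjugate addition and silyl trapping made nucleophilic, so the tether bond forms without a basic enolate that could deprotonate the α-CH2 of 25 or attack its esters. The silyl ethers, the PMB ether and the acetates should tolerate the Lewis acid at −78 °C, and the two new centres are again removed (step 19) or reset (step 20).

Step 19
Reactants: 26 β-hydroxy ketone
Product: 28 alkylidene ketone (E/Z mixture), via mesylate 27 (not isolated)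
Conditions: MsCl, Et3N, DMAP (cat.), CH2Cl2, 0 °C to rt
Reagents that add atoms: none
Why: Mesylation and E1cB elimination to the exocyclic enone, as in step 6.

Step 20
Reactants: 28 alkylidene ketone
Product: 29 ring A ketone (tether cis to the angular methyl)
Conditions: [(Ph3P)CuH]6, H2O (5 equiv), toluene, rt
Reagents that add atoms: none
Why: Copper hydride conjugate reduction as in step 7, chemoselective for the enone over the allyl ester and the acetates; axial protonation of the copper enolate anti to the axial methyl should again place the tether equatorial and cis to the angular methyl.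

Step 21
Reactants: 29 ring A ketone
Product: 30 ring A exocyclic methylene compound
Conditions: Zn, CH2Br2, TiCl4, THF/CH2Cl2, 0 °C to rt
Reagents that add atoms: dibromomethane, BrCBr
Why: Takai–Lombardo methylenation; the gem-dizinc reagent activated by TiCl4 converts the ketone into the 1,1-disubstituted alkene without base, so the α-stereocentre is not epimerised and the esters are untouched; it is placed here because a ketone 1,6 to the later aldehyde would divert the ketyl of step 26 into pinacol closure.

Step 22
Reactants: 30 methylene compound
Product: 31 ring A alcohol (free hydroxyl on the carbon next to the quaternary carbon)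
Conditions: PPTS, MeOH, rt
Reagents that add atoms: none
Why: Selective acid methanolysis of the triethylsilyl ether as in step 9; the exocyclic alkene, the PMB ether and the esters tolerate PPTS.

Step 23
Reactants: 31 ring A alcohol; 18 allyl but-2-ynoate
Product: 32 ring A (E)-β-alkoxycrotonate
Conditions: PMe3 (0.3 equiv), 18 (3 equiv), CH2Cl2, rt
Reagents that add atoms: none
Why: Phosphine-catalysed oxa-Michael addition to the ynoate as in step 11.

Step 24
Reactants: 32 ring A alkoxycrotonate
Product: 33 primary alcohol (3-hydroxypropyl chain on ring A)
Conditions: DDQ, CH2Cl2/pH 7 buffer, 0 °C to rt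
Reagents that add atoms: none
Why: DDQ removal of the PMB ether as in step 12; the unactivated exocyclic alkene is inert to DDQ.

Step 25
Reactants: 33 primary alcohol
Product: 34 ring A aldehyde (E)-β-alkoxycrotonate
Conditions: Dess–Martin periodinane, NaHCO3, CH2Cl2, 0 °C to rt
Reagents that add atoms: none
Why: Buffered Dess–Martin oxidation as in step 13.

Step 26
Reactants: 34 ring A aldehyde alkoxycrotonate
Product: 35 bis-oxepane with free ring B hydroxyl and two allyl ester arms
Conditions: SmI2 (3 equiv), MeOH (3 equiv), THF, 0 °C to rt
Reagents that add atoms: none
Why: Second use of the SmI2 ketyl–alkoxycrotonate cyclisation (7-exo-trig), closing ring B; the same chelate should place the hydroxyl trans to the ester arm and cis to the ring-fusion hydrogen, and the isolated 1,1-disubstituted alkene is not a competent radical acceptor under these conditions.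

Step 27
Reactants: 35 bis-oxepane alcohol
Product: 36 ring B triethylsilyl ether
Conditions: TESOTf, 2,6-lutidine, CH2Cl2, −78 °C
Reagents that add atoms: triethylsilyl trifluoromethanesulfonate, CC[Si](CC)(CC)OS(=O)(=O)C(F)(F)F
Why: Silylation of the hindered secondary alcohol with a silyl triflate; protection is needed because activation of the neighbouring acetic acid arm in step 29 would otherwise lactonise onto this hydroxyl.

Step 28
Reactants: 36 diallyl ester
Product: 37 diacid
Conditions: Pd(PPh3)4 (5 mol %), morpholine, THF, rt; dilute acid work-up
Reagents that add atoms: none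
Why: Tsuji–Trost deallylation; zerovalent palladium ionises the allyl esters to π-allyl complexes that morpholine captures, so both arms are freed without hydrogen and the exocyclic alkene is untouched.

Step 29
Reactants: 37 diacid
Product: 38 bis(N-acyloxyphthalimide)
Conditions: N-hydroxyphthalimide, N,N'-diisopropylcarbodiimide, DMAP (cat.), CH2Cl2, rt
Reagents that add atoms: N-hydroxyphthalimide, O=C1c2ccccc2C(=O)N1O
Why: Carbodiimide esterification gives the redox-active esters of both arms.

Step 30
Reactants: 38 bis(N-acyloxyphthalimide)
Product: 39 triethylsilyl ether of the target (both C(Me)2–O groups in place)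
Conditions: Ru(bpy)3Cl2 (1 mol %), Hantzsch ester (3 equiv), DMF, blue LEDs, rt
Reagents that add atoms: none
Why: Photoredox reductive decarboxylation of redox-active esters; single-electron reduction fragments each ester to phthalimide anion, CO2 and a primary alkyl radical, which abstracts hydrogen from the Hantzsch ester, so each arm becomes the second methyl and the ether-carbon stereocentres made in steps 14 and 26 disappear; no thiol is used, which protects the exocyclic alkene.

Step 31
Reactants: 39 triethylsilyl ether
Product: 40 target CNP0412606.2
Conditions: HF·pyridine, pyridine, THF, 0 °C to rt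
Reagents that add atoms: none
Why: Fluoride cleavage of the triethylsilyl ether under buffered conditions that leave the secondary and tertiary acetates and the exocyclic alkene unchanged.

## Compound list

1 | 2-methylcyclohex-2-en-1-one | CC1=CCCCC1=O | starting material
2 | (R)-2-methylcyclohex-2-en-1-ol | CC1=CCCC[C@H]1O | intermediate
3 | (R)-triethyl[(2-methylcyclohex-2-en-1-yl)oxy]silane | CC1=CCCC[C@H]1O[Si](CC)(CC)CC | intermediate
4 | (R)-3-methyl-4-(triethylsilyloxy)cyclohex-2-en-1-one | CC1=CC(=O)CC[C@H]1O[Si](CC)(CC)CC | intermediate
5 | 1-[(3-bromopropoxy)methyl]-4-methoxybenzene | COc1ccc(COCCCBr)cc1 | starting material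
6 | trimethylsilyl enol ether of (3R,4R)-3-[3-(4-methoxybenzyloxy)propyl]-3-methyl-4-(triethylsilyloxy)cyclohexanone, chain trans to OTES | C[Si](C)(C)OC1=C[C@@](C)(CCCOCc2ccc(OC)cc2)[C@H](O[Si](CC)(CC)CC)CC1 | intermediate
7 | 2-(tert-butyldiphenylsilyloxy)acetaldehyde | O=CCO[Si](c1ccccc1)(c1ccccc1)C(C)(C)C | starting material
8 | lithium enolate corresponding to 6 | [Li]OC1=C[C@@](C)(CCCOCc2ccc(OC)cc2)[C@H](O[Si](CC)(CC)CC)CC1 | intermediate (not isolated)
9 | (3R,4R)-2-[2-(tert-butyldiphenylsilyloxy)-1-hydroxyethyl]-3-[3-(4-methoxybenzyloxy)propyl]-3-methyl-4-(triethylsilyloxy)cyclohexan-1-one, mixture at C2 and the carbinol | CC(C)(C)[Si](c1ccccc1)(c1ccccc1)OCC(O)C1[C@@](C)(CCCOCc2ccc(OC)cc2)[C@H](O[Si](CC)(CC)CC)CCC1=O | intermediate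
10 | methanesulfonate of 9 | CC(C)(C)[Si](c1ccccc1)(c1ccccc1)OCC(OS(C)(=O)=O)C1[C@@](C)(CCCOCc2ccc(OC)cc2)[C@H](O[Si](CC)(CC)CC)CCC1=O | intermediate (not isolated)
11 | (3R,4R)-2-[2-(tert-butyldiphenylsilyloxy)ethylidene]-3-[3-(4-methoxybenzyloxy)propyl]-3-methyl-4-(triethylsilyloxy)cyclohexan-1-one, E/Z mixture | CC(C)(C)[Si](c1ccccc1)(c1ccccc1)OCC=C1[C@@](C)(CCCOCc2ccc(OC)cc2)[C@H](O[Si](CC)(CC)CC)CCC1=O | intermediate
12 | (2R,3R,4R)-2-[2-(tert-butyldiphenylsilyloxy)ethyl]-3-[3-(4-methoxybenzyloxy)propyl]-3-methyl-4-(triethylsilyloxy)cyclohexan-1-one | CC(C)(C)[Si](c1ccccc1)(c1ccccc1)OCC[C@@H]1[C@@](C)(CCCOCc2ccc(OC)cc2)[C@H](O[Si](CC)(CC)CC)CCC1=O | intermediate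
13 | dichlorocerium alkoxide of the tertiary alcohol from methyl addition to 12 | CC(C)(C)[Si](c1ccccc1)(c1ccccc1)OCC[C@@H]1[C@@](C)(CCCOCc2ccc(OC)cc2)[C@H](O[Si](CC)(CC)CC)CC[C@]1(C)O[Ce](Cl)Cl | intermediate (not isolated)
14 | (1S,2R,3R,4R)-2-[2-(tert-butyldiphenylsilyloxy)ethyl]-3-[3-(4-methoxybenzyloxy)propyl]-1,3-dimethyl-4-(triethylsilyloxy)cyclohexyl acetate | CC(C)(C)[Si](c1ccccc1)(c1ccccc1)OCC[C@@H]1[C@@](C)(CCCOCc2ccc(OC)cc2)[C@H](O[Si](CC)(CC)CC)CC[C@]1(C)OC(C)=O | intermediate
15 | (1S,2R,3R,4R)-2-[2-(tert-butyldiphenylsilyloxy)ethyl]-4-hydroxy-3-[3-(4-methoxybenzyloxy)propyl]-1,3-dimethylcyclohexyl acetate | CC(C)(C)[Si](c1ccccc1)(c1ccccc1)OCC[C@@H]1[C@@](C)(CCCOCc2ccc(OC)cc2)[C@H](O)CC[C@]1(C)OC(C)=O | intermediate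
16 | but-2-ynoic acid | CC#CC(=O)O | starting material
17 | allyl bromide | C=CCBr | starting material
18 | allyl but-2-ynoate | CC#CC(=O)OCC=C | intermediate
19 | allyl (E)-3-alkoxybut-2-enoate of alcohol 15 | CC(C)(C)[Si](c1ccccc1)(c1ccccc1)OCC[C@@H]1[C@@](C)(CCCOCc2ccc(OC)cc2)[C@H](O/C(C)=C/C(=O)OCC=C)CC[C@]1(C)OC(C)=O | intermediate
20 | primary alcohol from 19 (3-hydroxypropyl chain) | CC(C)(C)[Si](c1ccccc1)(c1ccccc1)OCC[C@@H]1[C@@](C)(CCCO)[C@H](O/C(C)=C/C(=O)OCC=C)CC[C@]1(C)OC(C)=O | intermediate
21 | aldehyde (E)-β-alkoxycrotonate, key-step precursor (3-oxopropyl chain) | CC(C)(C)[Si](c1ccccc1)(c1ccccc1)OCC[C@@H]1[C@@](C)(CCC=O)[C@H](O/C(C)=C/C(=O)OCC=C)CC[C@]1(C)OC(C)=O | intermediate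
22 | ring C hydroxy oxepane with allyl ester arm, key-step product | CC(C)(C)[Si](c1ccccc1)(c1ccccc1)OCC[C@@H]1[C@@]2(C)CC[C@@H](O)[C@](C)(CC(=O)OCC=C)O[C@@H]2CC[C@]1(C)OC(C)=O | intermediate
23 | ring C acetate of 22 | CC(C)(C)[Si](c1ccccc1)(c1ccccc1)OCC[C@@H]1[C@@]2(C)CC[C@@H](OC(C)=O)[C@](C)(CC(=O)OCC=C)O[C@@H]2CC[C@]1(C)OC(C)=O | intermediate
24 | primary alcohol from 23 (2-hydroxyethyl arm) | OCC[C@@H]1[C@@]2(C)CC[C@@H](OC(C)=O)[C@](C)(CC(=O)OCC=C)O[C@@H]2CC[C@]1(C)OC(C)=O | intermediate
25 | diacetate-half aldehyde (2-oxoethyl arm) | O=CC[C@@H]1[C@@]2(C)CC[C@@H](OC(C)=O)[C@](C)(CC(=O)OCC=C)O[C@@H]2CC[C@]1(C)OC(C)=O | intermediate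
26 | aldol adduct of 6 and 25, mixture at the two new centres | O=C1CC[C@@H](O[Si](CC)(CC)CC)[C@](C)(CCCOCc2ccc(OC)cc2)C1C(O)C[C@@H]1[C@@]2(C)CC[C@@H](OC(C)=O)[C@](C)(CC(=O)OCC=C)O[C@@H]2CC[C@]1(C)OC(C)=O | intermediate
27 | methanesulfonate of 26 | O=C1CC[C@@H](O[Si](CC)(CC)CC)[C@](C)(CCCOCc2ccc(OC)cc2)C1C(OS(C)(=O)=O)C[C@@H]1[C@@]2(C)CC[C@@H](OC(C)=O)[C@](C)(CC(=O)OCC=C)O[C@@H]2CC[C@]1(C)OC(C)=O | intermediate (not isolated)
28 | alkylidene ketone from 26, E/Z mixture | O=C1CC[C@@H](O[Si](CC)(CC)CC)[C@](C)(CCCOCc2ccc(OC)cc2)C1=CC[C@@H]1[C@@]2(C)CC[C@@H](OC(C)=O)[C@](C)(CC(=O)OCC=C)O[C@@H]2CC[C@]1(C)OC(C)=O | intermediate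
29 | ring A ketone, tether cis to the angular methyl | O=C1CC[C@@H](O[Si](CC)(CC)CC)[C@](C)(CCCOCc2ccc(OC)cc2)[C@H]1CC[C@@H]1[C@@]2(C)CC[C@@H](OC(C)=O)[C@](C)(CC(=O)OCC=C)O[C@@H]2CC[C@]1(C)OC(C)=O | intermediate
30 | ring A exocyclic methylene compound | C=C1CC[C@@H](O[Si](CC)(CC)CC)[C@](C)(CCCOCc2ccc(OC)cc2)[C@H]1CC[C@@H]1[C@@]2(C)CC[C@@H](OC(C)=O)[C@](C)(CC(=O)OCC=C)O[C@@H]2CC[C@]1(C)OC(C)=O | intermediate
31 | ring A alcohol | C=C1CC[C@@H](O)[C@](C)(CCCOCc2ccc(OC)cc2)[C@H]1CC[C@@H]1[C@@]2(C)CC[C@@H](OC(C)=O)[C@](C)(CC(=O)OCC=C)O[C@@H]2CC[C@]1(C)OC(C)=O | intermediate
32 | ring A allyl (E)-3-alkoxybut-2-enoate | C=C1CC[C@@H](O/C(C)=C/C(=O)OCC=C)[C@](C)(CCCOCc2ccc(OC)cc2)[C@H]1CC[C@@H]1[C@@]2(C)CC[C@@H](OC(C)=O)[C@](C)(CC(=O)OCC=C)O[C@@H]2CC[C@]1(C)OC(C)=O | intermediate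
33 | primary alcohol from 32 | C=C1CC[C@@H](O/C(C)=C/C(=O)OCC=C)[C@](C)(CCCO)[C@H]1CC[C@@H]1[C@@]2(C)CC[C@@H](OC(C)=O)[C@](C)(CC(=O)OCC=C)O[C@@H]2CC[C@]1(C)OC(C)=O | intermediate
34 | ring A aldehyde (E)-β-alkoxycrotonate | C=C1CC[C@@H](O/C(C)=C/C(=O)OCC=C)[C@](C)(CCC=O)[C@H]1CC[C@@H]1[C@@]2(C)CC[C@@H](OC(C)=O)[C@](C)(CC(=O)OCC=C)O[C@@H]2CC[C@]1(C)OC(C)=O | intermediate
35 | bis-oxepane with free ring B hydroxyl and two allyl ester arms | C=C1CC[C@H]2O[C@@](C)(CC(=O)OCC=C)[C@H](O)CC[C@]2(C)[C@H]1CC[C@@H]1[C@@]2(C)CC[C@@H](OC(C)=O)[C@](C)(CC(=O)OCC=C)O[C@@H]2CC[C@]1(C)OC(C)=O | intermediate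
36 | ring B triethylsilyl ether of 35 | C=C1CC[C@H]2O[C@@](C)(CC(=O)OCC=C)[C@H](O[Si](CC)(CC)CC)CC[C@]2(C)[C@H]1CC[C@@H]1[C@@]2(C)CC[C@@H](OC(C)=O)[C@](C)(CC(=O)OCC=C)O[C@@H]2CC[C@]1(C)OC(C)=O | intermediate
37 | diacid from 36 | C=C1CC[C@H]2O[C@@](C)(CC(=O)O)[C@H](O[Si](CC)(CC)CC)CC[C@]2(C)[C@H]1CC[C@@H]1[C@@]2(C)CC[C@@H](OC(C)=O)[C@](C)(CC(=O)O)O[C@@H]2CC[C@]1(C)OC(C)=O | intermediate
38 | bis(N-acyloxyphthalimide) of 37 | C=C1CC[C@H]2O[C@@](C)(CC(=O)ON3C(=O)c4ccccc4C3=O)[C@H](O[Si](CC)(CC)CC)CC[C@]2(C)[C@H]1CC[C@@H]1[C@@]2(C)CC[C@@H](OC(C)=O)[C@](C)(CC(=O)ON3C(=O)c4ccccc4C3=O)O[C@@H]2CC[C@]1(C)OC(C)=O | intermediate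
39 | triethylsilyl ether of the target | C=C1CC[C@H]2OC(C)(C)[C@H](O[Si](CC)(CC)CC)CC[C@]2(C)[C@H]1CC[C@@H]1[C@@]2(C)CC[C@@H](OC(C)=O)C(C)(C)O[C@@H]2CC[C@]1(C)OC(C)=O | intermediate
40 | CNP0412606.2 | C=C1CC[C@H]2OC(C)(C)[C@H](O)CC[C@]2(C)[C@H]1CC[C@@H]1[C@@]2(C)CC[C@@H](OC(C)=O)C(C)(C)O[C@@H]2CC[C@]1(C)OC(C)=O | target

## Step count and least certain steps

Total: 31 steps. Longest linear sequence: 30 steps (steps 1 to 9 and 11 to 31; step 10 is a side preparation).

**Step 14 (key step).**
- What may go wrong: closure of a seven-membered ring onto a fully substituted β-carbon is slower than the six-membered cases. The ketyl may be reduced on to the alkoxide, which after work-up is alcohol 20 and is simply re-oxidised. More seriously, part of the closure may run through a non-chelated transition state, eroding facial control at the carbinol carbon.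
- Fallback: take the carbinol configuration out of the radical step. The mixture of carbinol epimers of 22 is oxidised with Dess–Martin periodinane to the ring C oxepan-3-one F1. F1 is reduced with NaBH4 in MeOH at low temperature. Hydride should approach anti to the axial methyl on the neighbouring quaternary ether carbon, the situation of a 4,4-disubstituted 3-ketone in a terpenoid ring, and give the equatorial alcohol. The fallback sets out from 22 (as the epimer mixture) and comes back at 22.

**Step 11 (repeated as step 23).**
- What may go wrong: the neopentyl-like alcohol adds slowly to the β-methyl ynoate. The phosphine may then isomerise 18 to the allenoate and deliver the alkoxide to the γ-carbon, or oligomerise 18.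
- Fallback: acid-catalysed enol ether exchange in place of nucleophilic catalysis. Allyl acetoacetate and trimethyl orthoformate with an acid catalyst give allyl (E)-3-methoxybut-2-enoate F2. Heating 15 with F2 and PPTS in toluene, with removal of methanol, exchanges the alkoxy group through a mixed ketal. The fallback sets out from 15 and comes back at 19; the same exchange would carry 31 to 32.

**Step 7 (the same control is used again in step 20).**
- What may go wrong: the copper enolate may be protonated on the face syn to the ring methyl, if it reacts through the half-chair with the propyl chain and the silyloxy group axial. The arm would then be trans to the methyl.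
- Fallback: form the C–C bond on that same face instead of the C–H bond. Lithium enolate 8, released from 6 with MeLi as in step 5, is alkylated with tert-butyl bromoacetate in THF/DMPU to the tert-butyl keto ester F3. MeMgBr with CeCl3 adds to the ketone, and the tertiary alkoxide closes onto the ester to give the cis-fused γ-lactone F4. LiAlH4 reduces F4 to the diol F5. TBDPSCl and imidazole silylate the primary hydroxyl to give the tertiary alcohol F6. n-BuLi followed by Ac2O gives 14. The fallback sets out from 8 and comes back at 14.

**Step 18.**
- What may go wrong: the enol carbon of 6 sits beside the quaternary carbon, so addition to the activated aldehyde may be slow. The Lewis acid would then have time to strip the triethylsilyl group or to protodesilylate the enol silane to the parent ketone.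
- Fallback: union through a preformed metal enolate in place of Lewis acid activation. Enol silane 6 is cleaved with MeLi in THF at 0 °C to lithium enolate 8, exactly as in step 5. Aldehyde 25 is added at −78 °C and the aldolate is quenched with AcOH at −78 °C, a temperature at which the esters are not attacked. The fallback sets out from 6 and 25, passes through 8, comes back at 26 and makes no new compound (F0).

**Step 30.**
- What may go wrong: only one of the two esters may be reduced. The primary radical beside the fully substituted ether carbon may also undergo intramolecular hydrogen transfer, for example from an ethyl group on silicon, before it meets the donor.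
- Fallback: oxidative instead of reductive decarboxylation, directly on the diacid. Diacid 37 is irradiated (blue LEDs) in trifluoroethanol with catalytic 9-mesityl-10-methylacridinium tetrafluoroborate, catalytic diphenyl disulfide and a catalytic amine base. The carboxylates are oxidised, lose CO2, and the radicals are reduced by hydrogen transfer from the thiol. The fallback sets out from 37, comes back at 39 and makes no new compound (F0).

## Further compounds

F1 | step 14 | ring C oxepan-3-one (ketone in place of the carbinol of 22) | CC(C)(C)[Si](c1ccccc1)(c1ccccc1)OCC[C@@H]1[C@@]2(C)CCC(=O)[C@](C)(CC(=O)OCC=C)O[C@@H]2CC[C@]1(C)OC(C)=O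
F2 | step 11 | allyl (E)-3-methoxybut-2-enoate | CO/C(C)=C/C(=O)OCC=C
F3 | step 7 | tert-butyl keto ester (acetate arm cis to the ring methyl) | CC(C)(C)OC(=O)C[C@@H]1[C@@](C)(CCCOCc2ccc(OC)cc2)[C@H](O[Si](CC)(CC)CC)CCC1=O
F4 | step 7 | cis-fused γ-lactone | O=C1C[C@@H]2[C@@](C)(CCCOCc3ccc(OC)cc3)[C@H](O[Si](CC)(CC)CC)CC[C@]2(C)O1
F5 | step 7 | diol (primary and tertiary hydroxyl) | OCC[C@@H]1[C@@](C)(CCCOCc2ccc(OC)cc2)[C@H](O[Si](CC)(CC)CC)CC[C@]1(C)O
F6 | step 7 | tertiary alcohol with TBDPS-protected arm | CC(C)(C)[Si](c1ccccc1)(c1ccccc1)OCC[C@@H]1[C@@](C)(CCCOCc2ccc(OC)cc2)[C@H](O[Si](CC)(CC)CC)CC[C@]1(C)O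
F0 | step 18 | none | none
F0 | step 30 | none | none
A1 | alternative 1 | cyclobutane photoadduct (furanone-fused, ring A ketal, silyloxyethyl arm) | CC1(C)O[C@]23CCC4(OCCO4)[C@H](CCO[Si](C)(C)C(C)(C)C)[C@@]2(C)C[C@@H]3C1=O
A2 | alternative 2 | ring A cycloadduct with enol ether and formyl group | O=C[C@@H]1CC=C2OC(C)(C)[C@H](O[Si](C)(C)C(C)(C)C)CC[C@]2(C)[C@H]1CC[C@@H]3[C@@]4(C)CC[C@@H](OC(C)=O)C(C)(C)O[C@@H]4CC[C@]3(C)OC(C)=O
A3 | alternative 3 | trans-fused oxepane cyclohexanone with benzyloxyethyl arm | c1ccccc1COCC[C@@H]1[C@@]2(C)CC[C@@H](O)C(C)(C)O[C@@H]2CCC1=O
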